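**Retrosynthetic overview**
1. Last C–C bond, C6–C7: Pd(PPh3)4/InI turns an allylic isobutyrate into a nucleophilic 2-(methoxycarbonyl)allylindium, so the acrylate β-carbon becomes a donor. It attacks the C6 aldehyde, closes the ten-membered ring and sets C6 and C7; the γ-lactone then closes.
2. C3–C4: Nozaki–Hiyama–Kishi coupling of a C3 epoxy aldehyde with (Z)-3-iodobut-2-en-1-ol, then a double Swern oxidation to the Z-4-oxo-enal.
3. The epoxide comes from a catalyst-controlled organocatalytic epoxidation of an E-enal. The acrylate unit C11–C13 comes from a Baylis–Hillman reaction at the C7 aldehyde.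
4. C1–C10: a β-formylvinyl anion equivalent adds to a methyl ketone under 1,3-chelation (sets C10). C8–C9: proline aldol of acetone with 2,2-dimethoxyacetaldehyde (sets C8).
5. Order of ring formation: oxirane, then carbocycle, then lactone.

Assumption: positions follow germacrane numbering (ring C1–C10, acrylate/lactone carbons C11–C13, C14 on C10, C15 on C4); the target is (1R,2R,4Z,6R,7R,8R,10R).

**Step 1**
Reactants: 1 acetone; 2 2,2-dimethoxyacetaldehyde
Product: 3 (R)-4-hydroxy-5,5-dimethoxypentan-2-one
Conditions: L-proline (20 mol%), acetone (neat, excess), rt, 24 h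
Reagents that add atoms: none
Why: Proline-catalysed (List-type) enamine aldol, in which the acetone enamine attacks the Re face of the activated, non-enolisable aldehyde through the hydrogen-bonded chair transition state and sets C8 as R.

**Step 2**
Reactants: 4 3,3-diethoxyprop-1-yne
Product: 5 (E)-tributyl(3,3-diethoxyprop-1-enyl)stannane
Conditions: Bu3SnH (1.1 equiv), AIBN (5 mol%), neat, 80 °C
Reagents that add atoms: tributyltin hydride CCCC[SnH](CCCC)CCCC
Why: Radical hydrostannation of a terminal alkyne under equilibrating conditions gives mainly the terminal (E)-vinylstannane, the precursor of a β-formylvinyl anion equivalent.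

**Step 3**
Reactants: 3 (R)-4-hydroxy-5,5-dimethoxypentan-2-one; 5 (E)-tributyl(3,3-diethoxyprop-1-enyl)stannane
Product: 7 (2E,4R,6R)-1,1-diethoxy-7,7-dimethoxy-4-methylhept-2-ene-4,6-diol, via vinyllithium 6 (not isolated)
Conditions: 5 (2.3 equiv), n-BuLi (2.2 equiv), THF, -78 °C; then 3 premixed with MgBr2·OEt2 (1.5 equiv) in Et2O, -78 to -40 °C; pH 7 buffer
Reagents that add atoms: none
Why: Tin–lithium exchange gives a β-formylvinyl anion equivalent (d3 reagent) whose C1 adds to the C10 ketone held in a six-membered magnesium chelate with the C8 alkoxide, so axial attack (Cram 1,3-chelate model) places the C10 hydroxyl anti to the C8 oxygen along C7–C1, which is 10R.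

**Step 4**
Reactants: 7 (2E,4R,6R)-1,1-diethoxy-7,7-dimethoxy-4-methylhept-2-ene-4,6-diol
Product: 8 (2R,4R,5E)-7,7-diethoxy-4-hydroxy-1,1-dimethoxy-4-methylhept-5-en-2-yl 2-methylpropanoate
Conditions: (iPrCO)2O (1.2 equiv), Et3N, DMAP (10 mol%), CH2Cl2, 0 °C
Reagents that add atoms: isobutyric anhydride CC(C)C(=O)OC(=O)C(C)C
Why: DMAP-catalysed acylation takes only the secondary C8 alcohol, because the tertiary allylic C10 alcohol is too hindered.

**Step 5**
Reactants: 8 (2R,4R,5E)-7,7-diethoxy-4-hydroxy-1,1-dimethoxy-4-methylhept-5-en-2-yl 2-methylpropanoate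
Product: 9 (2R,4R,5E)-4-methyl-1,7-dioxo-4-(triethylsilyloxy)hept-5-en-2-yl 2-methylpropanoate
Conditions: Et3SiOTf (5 equiv), 2,6-lutidine (7 equiv), CH2Cl2, -20 to 0 °C; then H2O
Reagents that add atoms: triethylsilyl triflate CC[Si](CC)(CC)OS(=O)(=O)C(F)(F)F; water O
Why: Silyl triflate with 2,6-lutidine silylates the tertiary alcohol and converts both acetals into pyridinium-type salts that water hydrolyses under non-acidic conditions (Fujioka-type acetal cleavage), so the ester, the allylic ether and C8 are untouched and the C10 oxygen can no longer form a lactol with C7.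

**Step 6**
Reactants: 9 (2R,4R,5E)-4-methyl-1,7-dioxo-4-(triethylsilyloxy)hept-5-en-2-yl 2-methylpropanoate; 10 methyl acrylate
Product: 12 methyl (4R,6R,7E)-6-methyl-2-methylidene-3,4-bis(2-methylpropanoyloxy)-9-oxo-6-(triethylsilyloxy)non-7-enoate (both C3 epimers), via Baylis-Hillman alcohol 11 (not isolated)
Conditions: 10 (10 equiv, neat), DABCO (50 mol%), rt, 48 h; aqueous wash; then (iPrCO)2O, Et3N, DMAP (cat.), CH2Cl2, 0 °C
Reagents that add atoms: isobutyric anhydride CC(C)C(=O)OC(=O)C(C)C
Why: Morita–Baylis–Hillman reaction in which the DABCO–acrylate enolate adds far faster to the activated α-acyloxy aldehyde C7 than to the hindered conjugated C3 enal; capping with the same acyl group makes any 1,2-acyl shift between O7 and O8 degenerate, and the new C7 centre is erased in step 11.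

**Step 7**
Reactants: 12 methyl (4R,6R,7E)-6-methyl-2-methylidene-3,4-bis(2-methylpropanoyloxy)-9-oxo-6-(triethylsilyloxy)non-7-enoate
Product: 13 methyl (4R,6R)-6-[(2R,3R)-3-formyloxiran-2-yl]-2-methylidene-3,4-bis(2-methylpropanoyloxy)-6-(triethylsilyloxy)heptanoate (both C3 epimers)
Conditions: (R)-2-{bis[3,5-bis(trifluoromethyl)phenyl](trimethylsilyloxy)methyl}pyrrolidine (10 mol%), 35% aq H2O2 (1.3 equiv), CH2Cl2, rt
Reagents that add atoms: hydrogen peroxide OO
Why: Jørgensen-type iminium–enamine epoxidation in which hydroperoxide adds to C1 of the E-iminium ion on the face away from the CAr2OSiMe3 group and the enamine closes the ring, so the catalyst sets the trans-epoxide as 1R,2R.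

**Step 8**
Reactants: 14 but-2-yn-1-ol
Product: 16 (Z)-3-iodobut-2-en-1-ol, via vinylalanate 15 (not isolated)
Conditions: NaAlH2(OCH2CH2OMe)2 (1.5 equiv), THF, 0 °C to rt; then I2, THF, -78 °C
Reagents that add atoms: iodine II
Why: Hydroxyl-directed trans-hydroalumination of the propargylic alcohol gives a five-membered vinylalanate whose iodinolysis goes with retention, which fixes the Z geometry of C4=C5.

**Step 9**
Reactants: 13 methyl (4R,6R)-6-[(2R,3R)-3-formyloxiran-2-yl]-2-methylidene-3,4-bis(2-methylpropanoyloxy)-6-(triethylsilyloxy)heptanoate; 16 (Z)-3-iodobut-2-en-1-ol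
Product: 18 seco diol (13 with CHO replaced by CH(OH)-C(CH3)=CH-CH2OH; Z alkene; both C3 carbinol epimers; all other centres as in 13), via alkenylchromium 17 (not isolated)
Conditions: 16 (1.5 equiv), CrCl2 (4 equiv), NiCl2 (1 mol%), DMSO–THF, rt
Reagents that add atoms: none
Why: Nozaki–Hiyama–Kishi coupling, in which the alkenylchromium reagent forms with retention of the Z geometry, adds only to the aldehyde and tolerates epoxide, esters and free hydroxyl; the C3 epimer mixture does not matter because C3 becomes a ketone.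

**Step 10**
Reactants: 18 seco diol
Product: 19 seco (Z)-4-oxo-enal (18 with C3 oxidised to the ketone; C6 oxidised to the aldehyde)
Conditions: (COCl)2 (4 equiv), DMSO (8 equiv), CH2Cl2, -78 °C; Et3N (12 equiv), -78 to -30 °C; used at once
Reagents that add atoms: none
Why: Swern oxidation, in which both alcohols become alkoxysulfonium salts at -78 °C before base is added, so ketone and aldehyde appear together and the Z-hydroxy-enal that would close to a lactol or furan is never present.

**Step 11**
Reactants: 19 seco (Z)-4-oxo-enal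
Product: 22 10-O-triethylsilyl-1β,2α-epoxytagitinin C, via allylindium 20 (not isolated), via hydroxy ester 21 (not isolated)
Conditions: Pd(PPh3)4 (10 mol%), InI (2 equiv), THF, 2 mM (syringe pump, 10 h), rt; then PPTS (cat.), CH2Cl2, rt
Reagents that add atoms: none
Why: Proposed new method: zerovalent palladium ionises the allylic C7 isobutyrate and InI reduces the π-allylpalladium cation to a 2-(methoxycarbonyl)allylindium (polarity reversal of the acrylate β-carbon C7, an ester homoenolate equivalent) that adds through its γ-carbon to the C6 aldehyde, another acceptor carbon, via a chair transition state with C5 and C8 equatorial (6,7-anti, hence the trans-lactone) and on the alkene face anti to C9 with H8 eclipsing the ester (7R from 8R), while attack on the C3 ketone is excluded because it would place the trans-epoxide in a seven-membered ring; the closest known reaction types are the Pd(PPh3)4/InI carbonyl allylation with allylic esters and the CrCl2- or Zn-mediated macrocyclising 2-(alkoxycarbonyl)allylation of enals used for germacranolides.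

**Step 12**
Reactants: 22 10-O-triethylsilyl-1β,2α-epoxytagitinin C
Product: 23 1β,2α-epoxytagitinin C (CNP0273626.1)
Conditions: HF·pyridine, pyridine, THF, 0 °C
Reagents that add atoms: none
Why: Buffered fluoride cleavage of the tertiary triethylsilyl ether leaves the epoxy ketone, the α-methylene lactone and the ester intact and touches no stereocentre.

**Compound list**
1 | acetone | CC(C)=O | starting material
2 | 2,2-dimethoxyacetaldehyde | COC(OC)C=O | starting material
3 | (R)-4-hydroxy-5,5-dimethoxypentan-2-one | CC(=O)C[C@@H](O)C(OC)OC | intermediate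
4 | 3,3-diethoxyprop-1-yne | C#CC(OCC)OCC | starting material
5 | (E)-tributyl(3,3-diethoxyprop-1-enyl)stannane | CCCC[Sn](CCCC)(CCCC)/C=C/C(OCC)OCC | intermediate
6 | (E)-3,3-diethoxyprop-1-enyllithium | [Li]/C=C/C(OCC)OCC | intermediate
7 | (2E,4R,6R)-1,1-diethoxy-7,7-dimethoxy-4-methylhept-2-ene-4,6-diol | CCOC(OCC)/C=C/[C@](C)(O)C[C@@H](O)C(OC)OC | intermediate
8 | (2R,4R,5E)-7,7-diethoxy-4-hydroxy-1,1-dimethoxy-4-methylhept-5-en-2-yl 2-methylpropanoate | CCOC(OCC)/C=C/[C@](C)(O)C[C@@H](OC(=O)C(C)C)C(OC)OC | intermediate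
9 | (2R,4R,5E)-4-methyl-1,7-dioxo-4-(triethylsilyloxy)hept-5-en-2-yl 2-methylpropanoate | O=C/C=C/[C@](C)(O[Si](CC)(CC)CC)C[C@@H](OC(=O)C(C)C)C=O | intermediate
10 | methyl acrylate | C=CC(=O)OC | starting material
11 | methyl (4R,6R,7E)-3-hydroxy-6-methyl-2-methylidene-4-(2-methylpropanoyloxy)-9-oxo-6-(triethylsilyloxy)non-7-enoate (both C3 epimers) | O=C/C=C/[C@](C)(O[Si](CC)(CC)CC)C[C@@H](OC(=O)C(C)C)C(O)C(=C)C(=O)OC | intermediate
12 | methyl (4R,6R,7E)-6-methyl-2-methylidene-3,4-bis(2-methylpropanoyloxy)-9-oxo-6-(triethylsilyloxy)non-7-enoate (both C3 epimers) | O=C/C=C/[C@](C)(O[Si](CC)(CC)CC)C[C@@H](OC(=O)C(C)C)C(OC(=O)C(C)C)C(=C)C(=O)OC | intermediate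
13 | methyl (4R,6R)-6-[(2R,3R)-3-formyloxiran-2-yl]-2-methylidene-3,4-bis(2-methylpropanoyloxy)-6-(triethylsilyloxy)heptanoate (both C3 epimers) | O=C[C@@H]1O[C@H]1[C@](C)(O[Si](CC)(CC)CC)C[C@@H](OC(=O)C(C)C)C(OC(=O)C(C)C)C(=C)C(=O)OC | intermediate
14 | but-2-yn-1-ol | CC#CCO | starting material
15 | cyclic sodium vinylalanate (five-membered Al–C(CH3)=CH–CH2–O ring, two 2-methoxyethoxy groups on Al) | CC1=CCO[Al-]1(OCCOC)OCCOC.[Na+] | intermediate
16 | (Z)-3-iodobut-2-en-1-ol | C/C(I)=C/CO | intermediate
17 | (Z)-(4-hydroxybut-2-en-2-yl)chromium dichloride | C/C([Cr](Cl)Cl)=C/CO | intermediate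
18 | seco diol: C3 carbinol (both epimers), C6 CH2OH, 4Z alkene, 1R,2S trans-epoxide, 10R OSiEt3, 8R and C7 isobutyrates, methyl 2-methylidene ester | OC/C=C(/C)C(O)[C@@H]1O[C@H]1[C@](C)(O[Si](CC)(CC)CC)C[C@@H](OC(=O)C(C)C)C(OC(=O)C(C)C)C(=C)C(=O)OC | intermediate
19 | seco (Z)-4-oxo-enal: C3 ketone, C6 aldehyde, otherwise as 18 | O=C/C=C(/C)C(=O)[C@@H]1O[C@H]1[C@](C)(O[Si](CC)(CC)CC)C[C@@H](OC(=O)C(C)C)C(OC(=O)C(C)C)C(=C)C(=O)OC | intermediate
20 | (E)-2-(methoxycarbonyl)allylindium iodide isobutyrate (In on C13, C7=C11 alkene, C8 trans to C13) | O=C/C=C(/C)C(=O)[C@@H]1O[C@H]1[C@](C)(O[Si](CC)(CC)CC)C[C@@H](OC(=O)C(C)C)/C=C(/C[In](I)OC(=O)C(C)C)C(=O)OC | intermediate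
21 | ten-membered 6-hydroxy methyl ester (6R,7S; acrylate on C7; not yet lactonised) | C=C(C(=O)OC)[C@H]1[C@H](O)/C=C(/C)C(=O)[C@@H]2O[C@H]2[C@](C)(O[Si](CC)(CC)CC)C[C@H]1OC(=O)C(C)C | intermediate
22 | 10-O-triethylsilyl-1β,2α-epoxytagitinin C | C=C1C(=O)O[C@@H]2/C=C(/C)C(=O)[C@@H]3O[C@H]3[C@](C)(O[Si](CC)(CC)CC)C[C@@H](OC(=O)C(C)C)[C@@H]12 | intermediate
23 | 1β,2α-epoxytagitinin C, (1R,2R,4Z,6R,7R,8R,10R) | C=C1C(=O)O[C@@H]2/C=C(/C)C(=O)[C@@H]3O[C@H]3[C@](C)(O)C[C@@H](OC(=O)C(C)C)[C@@H]12 | target

**Step count:** 12 steps in total. The longest linear sequence is 10 steps (1, 3, 4, 5, 6, 7, 9, 10, 11, 12).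

**Steps most likely to fail, with fallbacks**

Step 11 carries the most risk. The allylindium may lose the C8 isobutyrate by 1,4-elimination. PPh3 may add to the ene-dicarbonyl or isomerise it from Z to E. The ten-membered closure may lose to oligomerisation, and the facial selectivity is only predicted. The fallback closes the ring with C3 still at the alcohol level, so no ene-dicarbonyl meets palladium or indium. It sets out from 18. MnO2 (CH2Cl2, rt) oxidises only the primary allylic alcohol, and the Z-hydroxy-enal closes to the 2,5-dihydrofuran-2-ol lactol F1. Pd(PPh3)4/InI in THF–H2O at high dilution then allylates the latent aldehyde, as in indium allylations of sugar lactols. PPTS completes lactonisation to the macrocyclic C3 carbinol lactone F2. Dess–Martin periodinane oxidises the allylic C3 alcohol, and the route is rejoined at 22.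

Step 6 is second. Two days with DABCO can epimerise the α-acyloxy aldehyde at C8, and the C3 enal may compete. The fallback replaces amine catalysis with a preformed, non-basic α-acrylate anion equivalent. It sets out from 9. Methyl propiolate is hydroaluminated (iBu2AlH, N-methylmorpholine N-oxide, THF, 0 °C) to methyl 2-(diisobutylalumanyl)prop-2-enoate F3. One equivalent is added to 9 at -78 °C, where the chelating α-acyloxy aldehyde reacts first. This gives 11, and the route is rejoined there before the acylation.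

Step 7 is third. Hydroperoxide must attack a β-carbon next to a fully substituted carbon, which may be too slow for iminium catalysis. The fallback moves the epoxidation to the allylic alcohol level. It sets out from 12. NaBH4/CeCl3·7H2O (MeOH, -78 °C) gives the E-allylic alcohol F4. Sharpless asymmetric epoxidation (Ti(OiPr)4, L-(+)-diisopropyl tartrate, t-BuOOH, 4 Å sieves, CH2Cl2, -20 °C) gives the epoxy alcohol F5 with reagent control. Dess–Martin periodinane (NaHCO3, CH2Cl2) then returns to the route at 13.

**Further compounds**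
F1 | step 11 | 2,5-dihydrofuran-2-ol lactol (ring O between C3 and C6, C6 hemiacetal, C4 methyl; side chain as in 18) | OC1C=C(C)C(O1)[C@@H]2O[C@H]2[C@](C)(O[Si](CC)(CC)CC)C[C@@H](OC(=O)C(C)C)C(OC(=O)C(C)C)C(=C)C(=O)OC
F2 | step 11 | macrocyclic C3 carbinol lactone (22 with C3 as CHOH, both epimers) | C=C1C(=O)O[C@@H]2/C=C(/C)C(O)[C@@H]3O[C@H]3[C@](C)(O[Si](CC)(CC)CC)C[C@@H](OC(=O)C(C)C)[C@@H]12
F3 | step 6 | methyl 2-(diisobutylalumanyl)prop-2-enoate | C=C([Al](CC(C)C)CC(C)C)C(=O)OC
F4 | step 7 | E-allylic alcohol (12 with CHO reduced to CH2OH) | OC/C=C/[C@](C)(O[Si](CC)(CC)CC)C[C@@H](OC(=O)C(C)C)C(OC(=O)C(C)C)C(=C)C(=O)OC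
F5 | step 7 | epoxy alcohol (13 with CHO as CH2OH, same trans-epoxide) | OC[C@@H]1O[C@H]1[C@](C)(O[Si](CC)(CC)CC)C[C@@H](OC(=O)C(C)C)C(OC(=O)C(C)C)C(=C)C(=O)OC
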